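**Retrosynthetic overview**
1. Both anhydride rings (ring A and ring B) are closed together in the last step, from a tetraester that holds two cis-butenedioate units.
2. Ring B carbons: the cis-diester comes from a (Z)-enol triflate by Pd/CO/MeOH; the triflate comes from a β-keto ester made by Roskamp homologation of an α-chiral aldehyde and alkylation with an α-bromo ketone.
3. Key disconnection: the bond between the stereocentre and the CH2 group of ring A, made by an enantioselective radical α-alkylation of a C7 aldehyde (photoredox plus enamine catalysis). The aldehyde carbon later becomes a ring B carbon.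
4. Ring A carbons: the allylic bromide used as radical precursor comes from acylative opening of a symmetric 2,5-dihydrofuran-3,4-diester, itself built by Michael/Dieckmann reaction, triflation and carbonylation.
5. Order: ring A skeleton (open cis-diester), then the stereocentre, then the ring B skeleton, then closure of rings A and B.

Assumption: the imidazolidinone enamine reacts on the face opposite its 5-methyl group, which for the (2S,5R) catalyst is the Re face and gives the S centre; if the sense proves opposite, the (2R,5S) catalyst is used.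

**Step 1**
Reactants: 1 methyl glycolate (methyl 2-hydroxyacetate); 2 methyl acrylate
Product: 4 methyl 4-oxotetrahydrofuran-3-carboxylate (racemic), via oxa-Michael adduct 3 (not isolated)
Conditions: NaH, Et2O then DMSO, 0 °C to rt; aq. HCl work-up
Reagents that add atoms: none
Why: One-pot oxa-Michael addition/Dieckmann condensation, in which the sodium alkoxide of 1 adds to 2 and the ester enolate of 3 closes onto the glycolate ester, a long-established preparation of this five-membered β-keto ester.

**Step 2**
Reactants: 4 methyl 4-oxotetrahydrofuran-3-carboxylate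
Product: 5 methyl 4-{[(trifluoromethyl)sulfonyl]oxy}-2,5-dihydrofuran-3-carboxylate
Conditions: Tf2O, iPr2NEt, CH2Cl2, −78 °C
Reagents that add atoms: trifluoromethanesulfonic anhydride, O=S(=O)(OS(=O)(=O)C(F)(F)F)C(F)(F)F
Why: Enol triflate formation from a cyclic β-keto ester, where the ring forces the triflate and the ester onto the same side of the new double bond.

**Step 3**
Reactants: 5 methyl 4-{[(trifluoromethyl)sulfonyl]oxy}-2,5-dihydrofuran-3-carboxylate
Product: 6 dimethyl 2,5-dihydrofuran-3,4-dicarboxylate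
Conditions: Pd(OAc)2 (5 mol%), PPh3 (10 mol%), CO (1 atm), MeOH, Et3N, DMF, 60 °C
Reagents that add atoms: carbon monoxide, [C-]#[O+]; methanol, CO
Why: Palladium-catalysed methoxycarbonylation of a vinyl triflate (oxidative addition, CO insertion, methanolysis), a routine conversion of a β-keto ester into a cis-butenedioate.

**Step 4**
Reactants: 6 dimethyl 2,5-dihydrofuran-3,4-dicarboxylate
Product: 7 dimethyl (2E)-2-[(acetyloxy)methyl]-3-(bromomethyl)but-2-enedioate (ester groups cis)
Conditions: AcBr (1.2 equiv), ZnBr2 (10 mol%), CH2Cl2, 0 °C to rt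
Reagents that add atoms: acetyl bromide, CC(=O)Br
Why: Lewis-acid-promoted acylative ether cleavage (O-acetylation to an oxonium ion, then SN2 attack of bromide at the allylic CH2), as known for 2,5-dihydrofuran itself; 6 is symmetric, so only one bromo acetate can form and the cis-diester geometry is inherited from the ring.

**Step 5 (key step)**
Reactants: 7 dimethyl (2E)-2-[(acetyloxy)methyl]-3-(bromomethyl)but-2-enedioate; 8 heptanal
Product: 9 dimethyl (2Z)-2-[(acetyloxy)methyl]-3-[(2S)-2-formylheptyl]but-2-enedioate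
Conditions: fac-tris(2-phenylpyridinato)iridium, Ir(ppy)3 (0.5 mol%), (2S,5R)-2-tert-butyl-3,5-dimethylimidazolidin-4-one·CF3SO3H (20 mol%), 2,6-lutidine (2 equiv), 8 (2 equiv), DMF, blue LEDs, 10 °C
Reagents that add atoms: none
Why: Proposed new method: photoexcited Ir(ppy)3 reduces the allylic C–Br bond of 7 (a vinylogous α-bromo ester) to an electron-poor 2,3-bis(methoxycarbonyl)allyl radical, which adds through its unhindered CH2 end to the Re face of the (E)-enamine of 8 (the 5-methyl group of the catalyst screens the Si face, which sets the S centre), and oxidation of the α-amino radical then hydrolysis of the iminium ion release 9; the closest known reaction type is the MacMillan photoredox/enamine α-alkylation of aldehydes with bromomalonates, phenacyl bromides and electron-poor benzyl bromides.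

**Step 6**
Reactants: 9 dimethyl (2Z)-2-[(acetyloxy)methyl]-3-[(2S)-2-formylheptyl]but-2-enedioate; 10 ethyl diazoacetate
Product: 11 dimethyl (2Z)-2-[(acetyloxy)methyl]-3-[(2S)-2-(3-ethoxy-3-oxopropanoyl)heptyl]but-2-enedioate
Conditions: SnCl2 (10 mol%), CH2Cl2, rt
Reagents that add atoms: none
Why: Roskamp reaction, in which tin dichloride-catalysed addition of the diazo ester to the aldehyde, 1,2-hydride shift and loss of N2 give the β-keto ester under non-basic conditions, so the α-stereocentre is not epimerised and the esters, the acetate and the hindered alkene are untouched.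

**Step 7**
Reactants: 11 dimethyl (2Z)-2-[(acetyloxy)methyl]-3-[(2S)-2-(3-ethoxy-3-oxopropanoyl)heptyl]but-2-enedioate; 12 1-bromohexan-2-one
Product: 13 dimethyl (2Z)-2-[(acetyloxy)methyl]-3-[(2S)-2-[2-(ethoxycarbonyl)-4-oxooctanoyl]heptyl]but-2-enedioate (both epimers at the carbon between the carbonyl groups)
Conditions: K2CO3, acetone, rt
Reagents that add atoms: none
Why: C-alkylation of a β-keto ester enolate with an α-bromo ketone (SN2), where carbonate removes only the doubly activated C–H, which also shields the neighbouring stereocentre from enolisation; the new centre is irrelevant because it becomes sp2 in step 8.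

**Step 8**
Reactants: 13 dimethyl (2Z)-2-[(acetyloxy)methyl]-3-[(2S)-2-[2-(ethoxycarbonyl)-4-oxooctanoyl]heptyl]but-2-enedioate
Product: 14 dimethyl (2Z)-2-[(acetyloxy)methyl]-3-[(2S,3Z)-4-(ethoxycarbonyl)-6-oxo-2-pentyl-3-{[(trifluoromethyl)sulfonyl]oxy}dec-3-en-1-yl]but-2-enedioate
Conditions: Tf2O, sat. aq. LiOH, toluene, 5 °C
Reagents that add atoms: trifluoromethanesulfonic anhydride, O=S(=O)(OS(=O)(=O)C(F)(F)F)C(F)(F)F
Why: Chelation-controlled (Z)-selective enol triflate formation (Frantz-type aqueous LiOH/Tf2O conditions), in which the lithium-chelated enolate of the β-keto ester is trapped on oxygen with triflate and ester cis, the aqueous medium keeps Tf2O from activating the 1,4-diketone towards furan formation, and any E isomer can still equilibrate later through the dienolate of the 2-oxohexyl group.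

**Step 9**
Reactants: 14 dimethyl (2Z)-2-[(acetyloxy)methyl]-3-[(2S,3Z)-4-(ethoxycarbonyl)-6-oxo-2-pentyl-3-{[(trifluoromethyl)sulfonyl]oxy}dec-3-en-1-yl]but-2-enedioate
Product: 15 dimethyl (2Z)-2-[(acetyloxy)methyl]-3-[(2S,3Z)-4-(ethoxycarbonyl)-3-(methoxycarbonyl)-6-oxo-2-pentyldec-3-en-1-yl]but-2-enedioate
Conditions: Pd(OAc)2 (5 mol%), 1,3-bis(diphenylphosphino)propane (6 mol%), CO (1 atm), MeOH, Et3N, DMF, 40 °C
Reagents that add atoms: carbon monoxide, [C-]#[O+]; methanol, CO
Why: Palladium-catalysed methoxycarbonylation of the enol triflate with retention of alkene geometry gives the second cis-butenedioate, since oxidative addition to the vinyl triflate is much faster than ionisation of the hindered tetrasubstituted allylic acetate and triethylamine is too weak a base to touch the now allylic stereocentre.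

**Step 10**
Reactants: 15 dimethyl (2Z)-2-[(acetyloxy)methyl]-3-[(2S,3Z)-4-(ethoxycarbonyl)-3-(methoxycarbonyl)-6-oxo-2-pentyldec-3-en-1-yl]but-2-enedioate
Product: 17 3-[(2S)-2-[4-(2-oxohexyl)-2,5-dioxo-2,5-dihydrofuran-3-yl]heptyl]-4-(hydroxymethyl)furan-2,5-dione, via tetracarboxylic acid 16 (not isolated)
Conditions: LiOH (8 equiv), THF/H2O, 0 °C to rt; then 2 M HCl (pH 1), rt; toluene azeotrope, 40 °C
Reagents that add atoms: lithium hydroxide (aqueous), [Li+].[OH-]
Why: Saponification of the four esters and the acetate followed by acidification, after which each tetrasubstituted cis-butenedioic acid cyclodehydrates spontaneously to its maleic anhydride (rings A and B close together), while the CH2OH group stays free because it lies trans to the only carboxyl group with which it could lactonise.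

**Compound list**
1 | methyl glycolate | COC(=O)CO | starting material
2 | methyl acrylate | C=CC(=O)OC | starting material
3 | methyl 3-(2-methoxy-2-oxoethoxy)propanoate (oxa-Michael adduct) | COC(=O)COCCC(=O)OC | intermediate
4 | methyl 4-oxotetrahydrofuran-3-carboxylate (racemic) | COC(=O)C1COCC1=O | intermediate
5 | methyl 4-{[(trifluoromethyl)sulfonyl]oxy}-2,5-dihydrofuran-3-carboxylate | COC(=O)C1=C(OS(=O)(=O)C(F)(F)F)COC1 | intermediate
6 | dimethyl 2,5-dihydrofuran-3,4-dicarboxylate | COC(=O)C1=C(C(=O)OC)COC1 | intermediate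
7 | dimethyl (2E)-2-[(acetyloxy)methyl]-3-(bromomethyl)but-2-enedioate (ester groups cis) | BrC/C(C(=O)OC)=C(\COC(C)=O)C(=O)OC | intermediate
8 | heptanal | CCCCCCC=O | starting material
9 | dimethyl (2Z)-2-[(acetyloxy)methyl]-3-[(2S)-2-formylheptyl]but-2-enedioate | CCCCC[C@@H](C/C(C(=O)OC)=C(\COC(C)=O)C(=O)OC)C=O | intermediate
10 | ethyl diazoacetate | CCOC(=O)C=[N+]=[N-] | starting material
11 | dimethyl (2Z)-2-[(acetyloxy)methyl]-3-[(2S)-2-(3-ethoxy-3-oxopropanoyl)heptyl]but-2-enedioate | CCCCC[C@@H](C/C(C(=O)OC)=C(\COC(C)=O)C(=O)OC)C(=O)CC(=O)OCC | intermediate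
12 | 1-bromohexan-2-one | CCCCC(=O)CBr | starting material
13 | dimethyl (2Z)-2-[(acetyloxy)methyl]-3-[(2S)-2-[2-(ethoxycarbonyl)-4-oxooctanoyl]heptyl]but-2-enedioate (both epimers at the carbon between the carbonyl groups) | CCCCC[C@@H](C/C(C(=O)OC)=C(\COC(C)=O)C(=O)OC)C(=O)C(CC(=O)CCCC)C(=O)OCC | intermediate
14 | dimethyl (2Z)-2-[(acetyloxy)methyl]-3-[(2S,3Z)-4-(ethoxycarbonyl)-6-oxo-2-pentyl-3-{[(trifluoromethyl)sulfonyl]oxy}dec-3-en-1-yl]but-2-enedioate | CCCCC[C@@H](C/C(C(=O)OC)=C(\COC(C)=O)C(=O)OC)/C(OS(=O)(=O)C(F)(F)F)=C(\CC(=O)CCCC)C(=O)OCC | intermediate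
15 | dimethyl (2Z)-2-[(acetyloxy)methyl]-3-[(2S,3Z)-4-(ethoxycarbonyl)-3-(methoxycarbonyl)-6-oxo-2-pentyldec-3-en-1-yl]but-2-enedioate | CCCCC[C@@H](C/C(C(=O)OC)=C(\COC(C)=O)C(=O)OC)/C(C(=O)OC)=C(\CC(=O)CCCC)C(=O)OCC | intermediate
16 | (2Z)-2-[(2S,3Z)-3,4-dicarboxy-6-oxo-2-pentyldec-3-en-1-yl]-3-(hydroxymethyl)but-2-enedioic acid | CCCCC[C@@H](C/C(C(=O)O)=C(\CO)C(=O)O)/C(C(=O)O)=C(\CC(=O)CCCC)C(=O)O | intermediate
17 | 3-[(2S)-2-[4-(2-oxohexyl)-2,5-dioxo-2,5-dihydrofuran-3-yl]heptyl]-4-(hydroxymethyl)furan-2,5-dione | CCCCC[C@@H](CC1=C(CO)C(=O)OC1=O)C1=C(CC(=O)CCCC)C(=O)OC1=O | target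

**Totals**
Total step count: 10. Longest linear sequence: 10 steps (1 to 17).

**The three steps most likely to fail**

Step 5. Allylic bromides of this kind have not been used in photoredox/enamine alkylation. Bromide 7 may N-alkylate the amine catalyst, a polar background alkylation may erode the ee, and the iridium sensitiser may isomerise the cis-diester. The fallback sets out from 8 and comes back at 9. It replaces the catalytic enamine by a stoichiometric chiral one: 8 is condensed with (2S,5S)-2,5-diphenylpyrrolidine (4 Å molecular sieves, Et2O) to the enamine (E)-1-[(2S,5S)-2,5-diphenylpyrrolidin-1-yl]hept-1-ene F1. F1 and 7 are then coupled in a radical chain started by Ru(bpy)3Cl2 (1 mol%, divalent ruthenium, lower triplet energy) under blue light, with 2,6-lutidine in MeCN at −20 °C. The phenyl group syn to the enamine double bond blocks the Si face, and any polar alkylation of F1 by 7 would give the same product with the same facial bias. Aqueous acetic acid hydrolyses the iminium salt to 9 and returns the amine.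

Step 8. Compound 13 is a 1,4-diketone, so triflation may be diverted to a furan or a cyclopentenone, and the hindered tetrasubstituted enolate may react slowly or with poor Z selectivity. The fallback sets out from 11 and comes back at 15. It carries the side-chain ketone as an alkyne: 11 is alkylated with 1-bromohex-2-yne (K2CO3, acetone) to dimethyl (2Z)-2-[(acetyloxy)methyl]-3-[(2S)-2-[2-(ethoxycarbonyl)oct-4-ynoyl]heptyl]but-2-enedioate F2. F2 has no second ketone and is converted with Tf2O/aq. LiOH in toluene into the enol triflate dimethyl (2Z)-2-[(acetyloxy)methyl]-3-[(2S,3Z)-4-(ethoxycarbonyl)-2-pentyl-3-{[(trifluoromethyl)sulfonyl]oxy}dec-3-en-6-yn-1-yl]but-2-enedioate F3. Methoxycarbonylation as in step 9 gives dimethyl (2Z)-2-[(acetyloxy)methyl]-3-[(2S,3Z)-4-(ethoxycarbonyl)-3-(methoxycarbonyl)-2-pentyldec-3-en-6-yn-1-yl]but-2-enedioate F4. Gold-catalysed hydration (Ph3PAuNTf2, monovalent gold, wet dioxane, 60 °C) then gives 15; 5-exo attack of the neighbouring ester carbonyl on the alkyne carbon next to the CH2 group places the ketone at the 2-position of the hexyl chain.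

Step 9. Zerovalent palladium may ionise the allylic acetate of ring A to a π-allyl complex, and oxidative addition to the hindered tetrasubstituted triflate may be slow. The fallback sets out from 14 and comes back at 17. It removes the acetate before the palladium step: lipase-catalysed methanolysis (Candida antarctica lipase B, MeOH, tert-butyl methyl ether, 30 °C) gives dimethyl (2Z)-2-[(2S,3Z)-4-(ethoxycarbonyl)-6-oxo-2-pentyl-3-{[(trifluoromethyl)sulfonyl]oxy}dec-3-en-1-yl]-3-(hydroxymethyl)but-2-enedioate F5. The free allylic alcohol cannot ionise, so methoxycarbonylation under the step 9 conditions gives dimethyl (2Z)-2-[(2S,3Z)-4-(ethoxycarbonyl)-3-(methoxycarbonyl)-6-oxo-2-pentyldec-3-en-1-yl]-3-(hydroxymethyl)but-2-enedioate F6. The step 10 conditions convert F6 into 17.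

**Further compounds**
F1 | step 5 | (E)-1-[(2S,5S)-2,5-diphenylpyrrolidin-1-yl]hept-1-ene | CCCCC/C=C/N1[C@H](c2ccccc2)CC[C@H]1c1ccccc1
F2 | step 8 | dimethyl (2Z)-2-[(acetyloxy)methyl]-3-[(2S)-2-[2-(ethoxycarbonyl)oct-4-ynoyl]heptyl]but-2-enedioate | CCCCC[C@@H](C/C(C(=O)OC)=C(\COC(C)=O)C(=O)OC)C(=O)C(CC#CCCC)C(=O)OCC
F3 | step 8 | dimethyl (2Z)-2-[(acetyloxy)methyl]-3-[(2S,3Z)-4-(ethoxycarbonyl)-2-pentyl-3-{[(trifluoromethyl)sulfonyl]oxy}dec-3-en-6-yn-1-yl]but-2-enedioate | CCCCC[C@@H](C/C(C(=O)OC)=C(\COC(C)=O)C(=O)OC)/C(OS(=O)(=O)C(F)(F)F)=C(\CC#CCCC)C(=O)OCC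
F4 | step 8 | dimethyl (2Z)-2-[(acetyloxy)methyl]-3-[(2S,3Z)-4-(ethoxycarbonyl)-3-(methoxycarbonyl)-2-pentyldec-3-en-6-yn-1-yl]but-2-enedioate | CCCCC[C@@H](C/C(C(=O)OC)=C(\COC(C)=O)C(=O)OC)/C(C(=O)OC)=C(\CC#CCCC)C(=O)OCC
F5 | step 9 | dimethyl (2Z)-2-[(2S,3Z)-4-(ethoxycarbonyl)-6-oxo-2-pentyl-3-{[(trifluoromethyl)sulfonyl]oxy}dec-3-en-1-yl]-3-(hydroxymethyl)but-2-enedioate | CCCCC[C@@H](C/C(C(=O)OC)=C(\CO)C(=O)OC)/C(OS(=O)(=O)C(F)(F)F)=C(\CC(=O)CCCC)C(=O)OCC
F6 | step 9 | dimethyl (2Z)-2-[(2S,3Z)-4-(ethoxycarbonyl)-3-(methoxycarbonyl)-6-oxo-2-pentyldec-3-en-1-yl]-3-(hydroxymethyl)but-2-enedioate | CCCCC[C@@H](C/C(C(=O)OC)=C(\CO)C(=O)OC)/C(C(=O)OC)=C(\CC(=O)CCCC)C(=O)OCC
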